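## Retrosynthetic overview

1. The γ-butyrolactone on C3 of the pyrrolo[1,2-a]azepine is added last, by lactam-selective reductive vinylogous Mannich addition of a 2-silyloxyfuran to a C3 lactam, then hydrogenation.
2. The furo[3,2-b]furanone is unfolded to a 3,5-disubstituted tetronic acid: the lactone ring is opened at O4–C5 (propanoate arm on C6a), C2–CH3 is traced back to a lactone carbonyl, and C3–C3a to the enol double bond.
3. Key disconnection C9–C3: a one-pot addition / intramolecular Wittig / Claisen sequence of an azepin-7-yl α-hydroxy ester with Ph3P=C=C=O builds the furanone ring and moves the azepine unit from O4 to C3.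
4. Feature that allows it: C3 of the tetrahydrofuran ring lies between O1–C2 and C3a–O4, so this ring is a reduced 4-hydroxyfuran-2(5H)-one whose C3 is an enol carbon, and C9 is the allylic end of the azepine C7–C8–C9 unit. An O4–C7 allyl vinyl ether therefore delivers C3 to C9, and the tether oxygen stays as lactone oxygen O4.
5. Fragments and ring order: (2R,3S)-methylmalic acid (from dimethyl D-malate) and a 7-hydroxy-8-ene pyrroloazepinone (lactam from the pool, azepine by ring-closing metathesis); then the furanone ring (key step), the lactone ring of the furofuranone, and the butyrolactone on C3.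

Key step: step 8

Remark: positions are numbered as in pyrrolo[1,2-a]azepine (C1 to C9a, N4) and furo[3,2-b]furan-5-one (O1, C2, C3, C3a, O4, C5, C6, C6a); (5S)-5-ethenylpyrrolidin-2-one and (2S)-2-(2-bromoethyl)oxirane are taken as purchasable single enantiomers.

## Route

Step 1
Reactants: 1 dimethyl (R)-malate
Product: 2 dimethyl (2R,3S)-2-hydroxy-3-methylbutanedioate
Conditions: LiN(i-Pr)2 (2.2 equiv), THF, −78 to −20 °C; MeI, −78 to 0 °C
Reagents that add atoms: iodomethane, CI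
Why: Fráter–Seebach alkylation, in which the chelated lithium alkoxide enolate is methylated anti to the alkoxide oxygen, should give the anti (2R,3S) diester and so set the methyl-bearing carbon (future C6) from the pool stereocentre (future C6a).

Step 2
Reactants: 2 dimethyl (2R,3S)-2-hydroxy-3-methylbutanedioate
Product: 3 (2R,3S)-2-hydroxy-3-methylbutanedioic acid
Conditions: LiOH·H2O (2.5 equiv), THF/H2O, 0 °C to rt; then aq. HCl
Reagents that add atoms: lithium hydroxide, [Li+].[OH-]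
Why: Ester saponification at low temperature, under which the α-stereocentre of the dicarboxylate is not expected to epimerise.

Step 3
Reactants: 4 (5S)-5-ethenylpyrrolidin-2-one; 5 (2S)-2-(2-bromoethyl)oxirane
Product: 6 (5S)-5-ethenyl-1-{2-[(2S)-oxiran-2-yl]ethyl}pyrrolidin-2-one
Conditions: NaH, DMF, 0 °C to rt
Reagents that add atoms: none
Why: SN2 N-alkylation of the sodium lactamate at the primary bromide, which should outrun epoxide opening; neither stereocentre takes part.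

Step 4
Reactants: 6 (5S)-5-ethenyl-1-{2-[(2S)-oxiran-2-yl]ethyl}pyrrolidin-2-one
Product: 7 (5S)-5-ethenyl-1-[(3S)-3-hydroxypent-4-en-1-yl]pyrrolidin-2-one
Conditions: Me3S+ I− (3 equiv), n-BuLi (2.9 equiv), THF, −10 °C to rt
Reagents that add atoms: trimethylsulfonium iodide, C[S+](C)C.[I-]
Why: Sulfonium ylide homologation of a terminal epoxide to an allylic alcohol (the ylide opens the epoxide at CH2 and excess ylide eliminates Me2S from the sulfonium alkoxide); the carbinol C–O bond is never broken, so the configuration of 5 is kept as (S) at future C7.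

Step 5
Reactants: 7 (5S)-5-ethenyl-1-[(3S)-3-hydroxypent-4-en-1-yl]pyrrolidin-2-one
Product: 8 (7S,9aS)-7-hydroxy-1,2,5,6,7,9a-hexahydro-3H-pyrrolo[1,2-a]azepin-3-one
Conditions: (H2IMes)(PCy3)Cl2Ru=CHPh (second-generation Grubbs catalyst, 5 mol%), CH2Cl2 (0.005 M), 40 °C
Reagents that add atoms: none
Why: Ring-closing metathesis of the two terminal alkenes should close the azepine ring as its C8=C9 (Z) alkene with loss of ethene, the lactam holding both chains in reach; both stereocentres are untouched.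

Step 6
Reactants: 3 (2R,3S)-2-hydroxy-3-methylbutanedioic acid; 8 (7S,9aS)-7-hydroxy-1,2,5,6,7,9a-hexahydro-3H-pyrrolo[1,2-a]azepin-3-one
Product: 11 (2S,3R)-3-hydroxy-2-methyl-4-oxo-4-{[(7S,9aS)-3-oxo-2,3,5,6,7,9a-hexahydro-1H-pyrrolo[1,2-a]azepin-7-yl]oxy}butanoic acid, via trifluoroacetoxy anhydride 9 (not isolated), via trifluoroacetate ester acid 10 (not isolated)
Conditions: (CF3CO)2O, 0 °C to rt, then evaporation; 8, THF, 0 °C to rt (no base); MeOH, rt
Reagents that add atoms: none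
Why: Mixed-anhydride acylation: (CF3CO)2O turns 3 into its O-trifluoroacetyl cyclic anhydride, which alcohol 8 should open at the carbonyl next to the trifluoroacetoxy carbon (more electrophilic and less hindered than the one next to the methyl-bearing carbon) with retention at C7 because the C7–O bond is not broken, and methanol then removes the trifluoroacetate.

Step 7
Reactants: 11 (2S,3R)-3-hydroxy-2-methyl-4-oxo-4-{[(7S,9aS)-3-oxo-2,3,5,6,7,9a-hexahydro-1H-pyrrolo[1,2-a]azepin-7-yl]oxy}butanoic acid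
Product: 12 4-tert-butyl 1-[(7S,9aS)-3-oxo-2,3,5,6,7,9a-hexahydro-1H-pyrrolo[1,2-a]azepin-7-yl] (2R,3S)-2-hydroxy-3-methylbutanedioate
Conditions: tert-butyl 2,2,2-trichloroacetimidate (2 equiv), CH2Cl2/cyclohexane, rt
Reagents that add atoms: tert-butyl 2,2,2-trichloroacetimidate, CC(C)(C)OC(=N)C(Cl)(Cl)Cl
Why: tert-Butyl esterification by acid-promoted O-alkylation with the trichloroacetimidate; without added Lewis acid only the carboxylic acid is acidic enough to activate the imidate, so the secondary alcohol should stay free.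

Step 8
Reactants: 12 4-tert-butyl 1-[(7S,9aS)-3-oxo-2,3,5,6,7,9a-hexahydro-1H-pyrrolo[1,2-a]azepin-7-yl] (2R,3S)-2-hydroxy-3-methylbutanedioate; 13 (triphenylphosphoranylidene)ketene
Product: 16 tert-butyl (2S)-2-{(2R)-3-hydroxy-5-oxo-4-[(9R,9aS)-3-oxo-2,3,5,6,9,9a-hexahydro-1H-pyrrolo[1,2-a]azepin-9-yl]-2,5-dihydrofuran-2-yl}propanoate, via acyl ylide 14 (not isolated), via allyl tetronate 15 (not isolated)
Conditions: 13 (1.2 equiv), toluene, 60 °C; then 120 °C (sealed tube)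
Reagents that add atoms: none
Why: The hydroxyl of 12 adds across the cumulated C=C of 13 to give acyl ylide 14, whose ylide carbon attacks the neighbouring azepinyl ester carbonyl in an intramolecular Wittig olefination (5-exo-trig, loss of Ph3PO) that closes the 4-alkoxyfuran-2(5H)-one ring and leaves the azepinyl oxygen on the new enol carbon, so that 15 is an allyl vinyl ether. On heating, 15 should undergo a Claisen [3,3] shift through a six-membered transition state spanning O–C7–C8=C9 of the azepine and C3a=C3 of the furanone, which forms the C9–C3 bond, moves the ring alkene to C7=C8 and, after enolisation, gives tetronic acid 16; the closest known reaction type is the domino addition–Wittig olefination–Claisen rearrangement of allyl α-hydroxy esters with Ph3P=C=C=O to 3-allyltetronic acids. The only new stereocentre, C9, is set by suprafacial 1,3-transfer from the (7S)-carbinol: the furanone carbon must bond to C9 on the ring face that carried oxygen at C7, which is the face of C1 and opposite to H9a. Selectivity of the Wittig closure for the azepinyl ester over the tert-butyl ester is expected from ring size (five against six) and from the steric shielding of the tert-butyl ester. The step needs a concerted shift and not an ion-pair pathway, for which an apolar solvent and the lowest effective temperature are chosen, and the cyclic allyl unit fixes the regiochemistry at C9.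

Step 9
Reactants: 16 tert-butyl (2S)-2-{(2R)-3-hydroxy-5-oxo-4-[(9R,9aS)-3-oxo-2,3,5,6,9,9a-hexahydro-1H-pyrrolo[1,2-a]azepin-9-yl]-2,5-dihydrofuran-2-yl}propanoate
Product: 17 tert-butyl (2S)-2-{(2R,3R,4S)-3-hydroxy-5-oxo-4-[(9R,9aS)-3-oxooctahydro-1H-pyrrolo[1,2-a]azepin-9-yl]oxolan-2-yl}propanoate
Conditions: H2 (60 bar), Rh/Al2O3 (5 wt% Rh), EtOAc/AcOH (10:1), 40 °C
Reagents that add atoms: none
Why: Heterogeneous syn-hydrogenation, which for 3,5-disubstituted tetronic acids delivers both hydrogens to the enol C=C from the face opposite the substituent on the sp3 ring carbon, should place the azepanyl group (future C3), the hydroxyl (future C3a) and the propanoate arm all cis, and saturates C7=C8 in the same operation.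

Step 10
Reactants: 17 tert-butyl (2S)-2-{(2R,3R,4S)-3-hydroxy-5-oxo-4-[(9R,9aS)-3-oxooctahydro-1H-pyrrolo[1,2-a]azepin-9-yl]oxolan-2-yl}propanoate
Product: 18 tert-butyl (2S)-2-{(2R,3R,4S)-5-oxo-4-[(9R,9aS)-3-oxooctahydro-1H-pyrrolo[1,2-a]azepin-9-yl]-3-[(triethylsilyl)oxy]oxolan-2-yl}propanoate
Conditions: Et3SiCl, imidazole, DMF, rt
Reagents that add atoms: chlorotriethylsilane, CC[Si](Cl)(CC)CC
Why: Silyl ether formation masks the only hydroxyl before the titanium reagent, under conditions too mild to epimerise the carbon α to the lactone carbonyl.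

Step 11
Reactants: 18 tert-butyl (2S)-2-{(2R,3R,4S)-5-oxo-4-[(9R,9aS)-3-oxooctahydro-1H-pyrrolo[1,2-a]azepin-9-yl]-3-[(triethylsilyl)oxy]oxolan-2-yl}propanoate
Product: 19 tert-butyl (2S)-2-{(2R,3R,4S)-5-methylidene-4-[(9R,9aS)-3-oxooctahydro-1H-pyrrolo[1,2-a]azepin-9-yl]-3-[(triethylsilyl)oxy]oxolan-2-yl}propanoate
Conditions: Cp2TiMe2 (3 equiv), toluene, 70 °C, dark
Reagents that add atoms: dimethyltitanocene, [CH3-].[CH3-].[Ti+4].[cH-]1cccc1.[cH-]1cccc1
Why: Petasis methylenation, in which thermally formed Cp2Ti=CH2 converts the γ-lactone carbonyl into the exocyclic enol ether; the lactone should react ahead of the bulky tert-butyl ester and the less electrophilic lactam, and the neutral conditions leave the adjacent stereocentre untouched.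

Step 12
Reactants: 19 tert-butyl (2S)-2-{(2R,3R,4S)-5-methylidene-4-[(9R,9aS)-3-oxooctahydro-1H-pyrrolo[1,2-a]azepin-9-yl]-3-[(triethylsilyl)oxy]oxolan-2-yl}propanoate
Product: 20 tert-butyl (2S)-2-{(2R,3R,4R,5S)-5-methyl-4-[(9R,9aS)-3-oxooctahydro-1H-pyrrolo[1,2-a]azepin-9-yl]-3-[(triethylsilyl)oxy]oxolan-2-yl}propanoate
Conditions: H2 (1 bar), Pd/C, EtOAc, Et3N (1 vol%), rt
Reagents that add atoms: none
Why: Heterogeneous hydrogenation of the exocyclic enol ether from the ring face opposite the three cis substituents should place the new methyl cis to them and so set future C2 as (S).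

Step 13
Reactants: 20 tert-butyl (2S)-2-{(2R,3R,4R,5S)-5-methyl-4-[(9R,9aS)-3-oxooctahydro-1H-pyrrolo[1,2-a]azepin-9-yl]-3-[(triethylsilyl)oxy]oxolan-2-yl}propanoate
Product: 22 (2S,3R,3aR,6S,6aR)-2,6-dimethyl-3-[(9R,9aS)-3-oxooctahydro-1H-pyrrolo[1,2-a]azepin-9-yl]hexahydrofuro[3,2-b]furan-5(2H)-one, via hydroxy acid 21 (not isolated)
Conditions: CF3CO2H/CH2Cl2/H2O (20:78:2), 0 °C to rt
Reagents that add atoms: none
Why: Acidolysis removes the triethylsilyl ether and the tert-butyl ester (loss of isobutene), and the cis-disposed hydroxyl and carboxylic acid should close the γ-lactone by lactonisation without touching a stereocentre.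

Step 14
Reactants: 23 3-methylfuran-2(5H)-one
Product: 24 triisopropyl[(3-methylfuran-2-yl)oxy]silane
Conditions: i-Pr3SiOTf, Et3N, CH2Cl2, 0 °C
Reagents that add atoms: triisopropylsilyl trifluoromethanesulfonate, CC(C)[Si](OS(=O)(=O)C(F)(F)F)(C(C)C)C(C)C
Why: Soft enolisation and O-silylation of the butenolide (silyl dienol ether formation) gives the aromatic 2-silyloxyfuran; no stereocentre is involved.

Step 15
Reactants: 22 (2S,3R,3aR,6S,6aR)-2,6-dimethyl-3-[(9R,9aS)-3-oxooctahydro-1H-pyrrolo[1,2-a]azepin-9-yl]hexahydrofuro[3,2-b]furan-5(2H)-one; 24 triisopropyl[(3-methylfuran-2-yl)oxy]silane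
Product: 26 (2S,3R,3aR,6S,6aR)-2,6-dimethyl-3-{(3S,9R,9aS)-3-[(2S)-4-methyl-5-oxo-2,5-dihydrofuran-2-yl]octahydro-1H-pyrrolo[1,2-a]azepin-9-yl}hexahydrofuro[3,2-b]furan-5(2H)-one, via silyl hemiaminal 25 (not isolated)
Conditions: IrCl(CO)(PPh3)2 (1 mol%), (Me2HSi)2O, toluene, rt; then 24, CF3CO2H, CH2Cl2, −40 to 0 °C
Reagents that add atoms: none
Why: Lactam-selective iridium-catalysed hydrosilylation gives the N,O-silyl acetal, which acid ionises to the bicyclic iminium ion that 24 traps in a vinylogous Mannich reaction; attack anti to the C9a–C9 bond should give the 3,9a-trans pyrrolidine (C3 S) and the usual open transition state the (S)-butenolide carbon, as known for this reaction type on pyrrolo[1,2-a]azepin-3-ones that carry a lactone.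

Step 16
Reactants: 26 (2S,3R,3aR,6S,6aR)-2,6-dimethyl-3-{(3S,9R,9aS)-3-[(2S)-4-methyl-5-oxo-2,5-dihydrofuran-2-yl]octahydro-1H-pyrrolo[1,2-a]azepin-9-yl}hexahydrofuro[3,2-b]furan-5(2H)-one
Product: 27 (2S,3R,3aR,6S,6aR)-2,6-dimethyl-3-{(3S,9R,9aS)-3-[(2S,4S)-4-methyl-5-oxooxolan-2-yl]octahydro-1H-pyrrolo[1,2-a]azepin-9-yl}hexahydrofuro[3,2-b]furan-5(2H)-one
Conditions: H2 (4 bar), Rh/Al2O3, EtOAc, rt
Reagents that add atoms: none
Why: Heterogeneous hydrogenation of the butenolide from the face opposite the pyrrolidine substituent should give the cis-2,4-disubstituted butyrolactone (methyl carbon S), the usual outcome for α-methylbutenolides of this type.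

## Compound list

1 | dimethyl (2R)-2-hydroxybutanedioate (dimethyl D-malate) | COC(=O)C[C@@H](O)C(=O)OC | starting material
2 | dimethyl (2R,3S)-2-hydroxy-3-methylbutanedioate | COC(=O)[C@@H](C)[C@@H](O)C(=O)OC | intermediate
3 | (2R,3S)-2-hydroxy-3-methylbutanedioic acid | OC(=O)[C@@H](C)[C@@H](O)C(=O)O | intermediate
4 | (5S)-5-ethenylpyrrolidin-2-one | C=C[C@@H]1CCC(=O)N1 | starting material
5 | (2S)-2-(2-bromoethyl)oxirane | BrCC[C@H]1CO1 | starting material
6 | (5S)-5-ethenyl-1-{2-[(2S)-oxiran-2-yl]ethyl}pyrrolidin-2-one | O=C1CC[C@@H](C=C)N1CC[C@H]1CO1 | intermediate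
7 | (5S)-5-ethenyl-1-[(3S)-3-hydroxypent-4-en-1-yl]pyrrolidin-2-one | O=C1CC[C@@H](C=C)N1CC[C@H](O)C=C | intermediate
8 | (7S,9aS)-7-hydroxy-1,2,5,6,7,9a-hexahydro-3H-pyrrolo[1,2-a]azepin-3-one | O[C@@H]1C=C[C@@H]2CCC(=O)N2CC1 | intermediate
9 | (3R,4S)-4-methyl-2,5-dioxooxolan-3-yl trifluoroacetate | O=C1OC(=O)[C@@H](C)[C@H]1OC(=O)C(F)(F)F | intermediate
10 | (2S,3R)-2-methyl-4-oxo-4-{[(7S,9aS)-3-oxo-2,3,5,6,7,9a-hexahydro-1H-pyrrolo[1,2-a]azepin-7-yl]oxy}-3-(trifluoroacetoxy)butanoic acid | OC(=O)[C@@H](C)[C@@H](OC(=O)C(F)(F)F)C(=O)O[C@@H]1C=C[C@@H]2CCC(=O)N2CC1 | intermediate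
11 | (2S,3R)-3-hydroxy-2-methyl-4-oxo-4-{[(7S,9aS)-3-oxo-2,3,5,6,7,9a-hexahydro-1H-pyrrolo[1,2-a]azepin-7-yl]oxy}butanoic acid | OC(=O)[C@@H](C)[C@@H](O)C(=O)O[C@@H]1C=C[C@@H]2CCC(=O)N2CC1 | intermediate
12 | 4-tert-butyl 1-[(7S,9aS)-3-oxo-2,3,5,6,7,9a-hexahydro-1H-pyrrolo[1,2-a]azepin-7-yl] (2R,3S)-2-hydroxy-3-methylbutanedioate | CC(C)(C)OC(=O)[C@@H](C)[C@@H](O)C(=O)O[C@@H]1C=C[C@@H]2CCC(=O)N2CC1 | intermediate
13 | (triphenylphosphoranylidene)ketene, Ph3P=C=C=O | O=C=C=P(c1ccccc1)(c1ccccc1)c1ccccc1 | starting material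
14 | 4-tert-butyl 1-[(7S,9aS)-3-oxo-2,3,5,6,7,9a-hexahydro-1H-pyrrolo[1,2-a]azepin-7-yl] (2R,3S)-3-methyl-2-{[(triphenylphosphoranylidene)acetyl]oxy}butanedioate | CC(C)(C)OC(=O)[C@@H](C)[C@@H](OC(=O)C=P(c1ccccc1)(c1ccccc1)c1ccccc1)C(=O)O[C@@H]1C=C[C@@H]2CCC(=O)N2CC1 | intermediate
15 | tert-butyl (2S)-2-[(2R)-5-oxo-3-{[(7S,9aS)-3-oxo-2,3,5,6,7,9a-hexahydro-1H-pyrrolo[1,2-a]azepin-7-yl]oxy}-2,5-dihydrofuran-2-yl]propanoate | CC(C)(C)OC(=O)[C@@H](C)[C@H]1OC(=O)C=C1O[C@@H]1C=C[C@@H]2CCC(=O)N2CC1 | intermediate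
16 | tert-butyl (2S)-2-{(2R)-3-hydroxy-5-oxo-4-[(9R,9aS)-3-oxo-2,3,5,6,9,9a-hexahydro-1H-pyrrolo[1,2-a]azepin-9-yl]-2,5-dihydrofuran-2-yl}propanoate | CC(C)(C)OC(=O)[C@@H](C)[C@H]1OC(=O)C([C@H]2C=CCCN3[C@H]2CCC3=O)=C1O | intermediate
17 | tert-butyl (2S)-2-{(2R,3R,4S)-3-hydroxy-5-oxo-4-[(9R,9aS)-3-oxooctahydro-1H-pyrrolo[1,2-a]azepin-9-yl]oxolan-2-yl}propanoate | CC(C)(C)OC(=O)[C@@H](C)[C@H]1OC(=O)[C@@H]([C@H]2CCCCN3[C@H]2CCC3=O)[C@H]1O | intermediate
18 | tert-butyl (2S)-2-{(2R,3R,4S)-5-oxo-4-[(9R,9aS)-3-oxooctahydro-1H-pyrrolo[1,2-a]azepin-9-yl]-3-[(triethylsilyl)oxy]oxolan-2-yl}propanoate | CC(C)(C)OC(=O)[C@@H](C)[C@H]1OC(=O)[C@@H]([C@H]2CCCCN3[C@H]2CCC3=O)[C@H]1O[Si](CC)(CC)CC | intermediate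
19 | tert-butyl (2S)-2-{(2R,3R,4S)-5-methylidene-4-[(9R,9aS)-3-oxooctahydro-1H-pyrrolo[1,2-a]azepin-9-yl]-3-[(triethylsilyl)oxy]oxolan-2-yl}propanoate | CC(C)(C)OC(=O)[C@@H](C)[C@H]1OC(=C)[C@@H]([C@H]2CCCCN3[C@H]2CCC3=O)[C@H]1O[Si](CC)(CC)CC | intermediate
20 | tert-butyl (2S)-2-{(2R,3R,4R,5S)-5-methyl-4-[(9R,9aS)-3-oxooctahydro-1H-pyrrolo[1,2-a]azepin-9-yl]-3-[(triethylsilyl)oxy]oxolan-2-yl}propanoate | CC(C)(C)OC(=O)[C@@H](C)[C@H]1O[C@@H](C)[C@@H]([C@H]2CCCCN3[C@H]2CCC3=O)[C@H]1O[Si](CC)(CC)CC | intermediate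
21 | (2S)-2-{(2R,3R,4S,5S)-3-hydroxy-5-methyl-4-[(9R,9aS)-3-oxooctahydro-1H-pyrrolo[1,2-a]azepin-9-yl]oxolan-2-yl}propanoic acid | OC(=O)[C@@H](C)[C@H]1O[C@@H](C)[C@@H]([C@H]2CCCCN3[C@H]2CCC3=O)[C@H]1O | intermediate
22 | (2S,3R,3aR,6S,6aR)-2,6-dimethyl-3-[(9R,9aS)-3-oxooctahydro-1H-pyrrolo[1,2-a]azepin-9-yl]hexahydrofuro[3,2-b]furan-5(2H)-one | C[C@@H]1O[C@H]2[C@H](OC(=O)[C@H]2C)[C@@H]1[C@H]1CCCCN2[C@H]1CCC2=O | intermediate
23 | 3-methylfuran-2(5H)-one | CC1=CCOC1=O | starting material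
24 | triisopropyl[(3-methylfuran-2-yl)oxy]silane | Cc1ccoc1O[Si](C(C)C)(C(C)C)C(C)C | intermediate
25 | (2S,3R,3aR,6S,6aR)-2,6-dimethyl-3-{(9R,9aS)-3-[(1,1,3,3-tetramethyldisiloxanyl)oxy]octahydro-1H-pyrrolo[1,2-a]azepin-9-yl}hexahydrofuro[3,2-b]furan-5(2H)-one (both epimers at the silyloxy carbon) | C[C@@H]1O[C@H]2[C@H](OC(=O)[C@H]2C)[C@@H]1[C@H]1CCCCN2[C@H]1CCC2O[Si](C)(C)O[SiH](C)C | intermediate
26 | (2S,3R,3aR,6S,6aR)-2,6-dimethyl-3-{(3S,9R,9aS)-3-[(2S)-4-methyl-5-oxo-2,5-dihydrofuran-2-yl]octahydro-1H-pyrrolo[1,2-a]azepin-9-yl}hexahydrofuro[3,2-b]furan-5(2H)-one | C[C@@H]1O[C@H]2[C@H](OC(=O)[C@H]2C)[C@@H]1[C@H]1CCCCN2[C@H]1CC[C@H]2[C@@H]1C=C(C)C(=O)O1 | intermediate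
27 | (2S,3R,3aR,6S,6aR)-2,6-dimethyl-3-{(3S,9R,9aS)-3-[(2S,4S)-4-methyl-5-oxooxolan-2-yl]octahydro-1H-pyrrolo[1,2-a]azepin-9-yl}hexahydrofuro[3,2-b]furan-5(2H)-one | C[C@@H]1O[C@H]2[C@H](OC(=O)[C@H]2C)[C@@H]1[C@H]1CCCCN2[C@H]1CC[C@H]2[C@@H]1C[C@H](C)C(=O)O1 | target

## Step count and risks

Total steps: 16. Longest linear sequence: 13 steps (steps 3 to 13, then 15 and 16, from 4 and 5).

The three steps most likely to fail:

**Step 8.** The Wittig closure may stall on the hindered secondary ester, the allyl tetronate may ionise before the sigmatropic shift and lose the face-selective transfer, or the tetronic acid may cyclise thermally onto the C7=C8 alkene. The fallback makes the bond first and the ring second. From 8, Johnson–Claisen rearrangement (MeC(OEt)3, cat. EtCO2H, 135 °C) should move an acetate unit to C9 with the same suprafacial course and give ethyl 2-[(9S,9aS)-3-oxo-2,3,5,6,9,9a-hexahydro-1H-pyrrolo[1,2-a]azepin-9-yl]acetate F1, which LiOH saponifies to 2-[(9S,9aS)-3-oxo-2,3,5,6,9,9a-hexahydro-1H-pyrrolo[1,2-a]azepin-9-yl]acetic acid F2. Carbodiimide esterification (EDC·HCl, DMAP) of F2 with the free hydroxyl of 12 should give 4-tert-butyl 1-[(7S,9aS)-3-oxo-2,3,5,6,7,9a-hexahydro-1H-pyrrolo[1,2-a]azepin-7-yl] (2R,3S)-3-methyl-2-({[(9S,9aS)-3-oxo-2,3,5,6,9,9a-hexahydro-1H-pyrrolo[1,2-a]azepin-9-yl]acetyl}oxy)butanedioate F3. Dieckmann cyclisation of F3 (LiN(SiMe3)2, THF, −78 to 0 °C), with the azepinyl alkoxide as leaving group (8 is recovered), closes the furanone ring and comes back to the route at 16.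

**Step 9.** Hydrogenation of the tetrasubstituted, acidic enol may stall or lose facial control. The fallback sets out from 16 and reduces an enone and a ketone instead. O-Methylation (Me3SiCHN2, MeOH/toluene) should give tert-butyl (2S)-2-{(2R)-3-methoxy-5-oxo-4-[(9R,9aS)-3-oxo-2,3,5,6,9,9a-hexahydro-1H-pyrrolo[1,2-a]azepin-9-yl]-2,5-dihydrofuran-2-yl}propanoate F4. MeLi (THF, −78 °C) followed by dilute acid (1,2-addition, loss of methanol) should give the furan-3(2H)-one tert-butyl (2S)-2-{(2R)-5-methyl-3-oxo-4-[(9R,9aS)-3-oxo-2,3,5,6,9,9a-hexahydro-1H-pyrrolo[1,2-a]azepin-9-yl]-2,3-dihydrofuran-2-yl}propanoate F5, which already carries the C2 methyl. Hydrogenation (H2, Pd/C) of the enone and of C7=C8 from the face opposite the propanoate arm should give tert-butyl (2S)-2-{(2R,4R,5S)-5-methyl-3-oxo-4-[(9R,9aS)-3-oxooctahydro-1H-pyrrolo[1,2-a]azepin-9-yl]oxolan-2-yl}propanoate F6. NaBH4 (MeOH, −40 °C), attacking from the same open face, should give tert-butyl (2S)-2-{(2R,3R,4S,5S)-3-hydroxy-5-methyl-4-[(9R,9aS)-3-oxooctahydro-1H-pyrrolo[1,2-a]azepin-9-yl]oxolan-2-yl}propanoate F7. CF3CO2H as in step 13 then comes back to the route at 22.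

**Step 11.** The titanium methylidene may also attack the lactam or the tert-butyl ester, or fail to reach the hindered lactone carbonyl. The fallback sets out from 18 and brings the methyl in as a nucleophile. i-Bu2AlH (CH2Cl2, −78 °C) should reduce only the lactone, to the lactol tert-butyl (2S)-2-{(2R,3R,4S)-5-hydroxy-4-[(9R,9aS)-3-oxooctahydro-1H-pyrrolo[1,2-a]azepin-9-yl]-3-[(triethylsilyl)oxy]oxolan-2-yl}propanoate F8. Ac2O/pyridine gives the anomeric acetate tert-butyl (2S)-2-{(2R,3R,4S)-5-acetoxy-4-[(9R,9aS)-3-oxooctahydro-1H-pyrrolo[1,2-a]azepin-9-yl]-3-[(triethylsilyl)oxy]oxolan-2-yl}propanoate F9. AlMe3 (CH2Cl2, −78 °C) then methylates the derived oxocarbenium ion; inside attack on the envelope with a pseudoaxial 3-silyloxy group (1,3-cis addition) should place the methyl cis to the silyloxy group and come back to the route at 20.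

Further compounds
F1 | step 8 | ethyl 2-[(9S,9aS)-3-oxo-2,3,5,6,9,9a-hexahydro-1H-pyrrolo[1,2-a]azepin-9-yl]acetate | CCOC(=O)C[C@H]1C=CCCN2[C@H]1CCC2=O
F2 | step 8 | 2-[(9S,9aS)-3-oxo-2,3,5,6,9,9a-hexahydro-1H-pyrrolo[1,2-a]azepin-9-yl]acetic acid | OC(=O)C[C@H]1C=CCCN2[C@H]1CCC2=O
F3 | step 8 | 4-tert-butyl 1-[(7S,9aS)-3-oxo-2,3,5,6,7,9a-hexahydro-1H-pyrrolo[1,2-a]azepin-7-yl] (2R,3S)-3-methyl-2-({[(9S,9aS)-3-oxo-2,3,5,6,9,9a-hexahydro-1H-pyrrolo[1,2-a]azepin-9-yl]acetyl}oxy)butanedioate | CC(C)(C)OC(=O)[C@@H](C)[C@@H](OC(=O)C[C@H]1C=CCCN2[C@H]1CCC2=O)C(=O)O[C@@H]1C=C[C@@H]2CCC(=O)N2CC1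
F4 | step 9 | tert-butyl (2S)-2-{(2R)-3-methoxy-5-oxo-4-[(9R,9aS)-3-oxo-2,3,5,6,9,9a-hexahydro-1H-pyrrolo[1,2-a]azepin-9-yl]-2,5-dihydrofuran-2-yl}propanoate | CC(C)(C)OC(=O)[C@@H](C)[C@H]1OC(=O)C([C@H]2C=CCCN3[C@H]2CCC3=O)=C1OC
F5 | step 9 | tert-butyl (2S)-2-{(2R)-5-methyl-3-oxo-4-[(9R,9aS)-3-oxo-2,3,5,6,9,9a-hexahydro-1H-pyrrolo[1,2-a]azepin-9-yl]-2,3-dihydrofuran-2-yl}propanoate | CC(C)(C)OC(=O)[C@@H](C)[C@H]1OC(C)=C([C@H]2C=CCCN3[C@H]2CCC3=O)C1=O
F6 | step 9 | tert-butyl (2S)-2-{(2R,4R,5S)-5-methyl-3-oxo-4-[(9R,9aS)-3-oxooctahydro-1H-pyrrolo[1,2-a]azepin-9-yl]oxolan-2-yl}propanoate | CC(C)(C)OC(=O)[C@@H](C)[C@H]1O[C@@H](C)[C@@H]([C@H]2CCCCN3[C@H]2CCC3=O)C1=O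
F7 | step 9 | tert-butyl (2S)-2-{(2R,3R,4S,5S)-3-hydroxy-5-methyl-4-[(9R,9aS)-3-oxooctahydro-1H-pyrrolo[1,2-a]azepin-9-yl]oxolan-2-yl}propanoate | CC(C)(C)OC(=O)[C@@H](C)[C@H]1O[C@@H](C)[C@@H]([C@H]2CCCCN3[C@H]2CCC3=O)[C@H]1O
F8 | step 11 | tert-butyl (2S)-2-{(2R,3R,4S)-5-hydroxy-4-[(9R,9aS)-3-oxooctahydro-1H-pyrrolo[1,2-a]azepin-9-yl]-3-[(triethylsilyl)oxy]oxolan-2-yl}propanoate (anomers) | CC(C)(C)OC(=O)[C@@H](C)[C@H]1OC(O)[C@@H]([C@H]2CCCCN3[C@H]2CCC3=O)[C@H]1O[Si](CC)(CC)CC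
F9 | step 11 | tert-butyl (2S)-2-{(2R,3R,4S)-5-acetoxy-4-[(9R,9aS)-3-oxooctahydro-1H-pyrrolo[1,2-a]azepin-9-yl]-3-[(triethylsilyl)oxy]oxolan-2-yl}propanoate (anomers) | CC(C)(C)OC(=O)[C@@H](C)[C@H]1OC(OC(C)=O)[C@@H]([C@H]2CCCCN3[C@H]2CCC3=O)[C@H]1O[Si](CC)(CC)CC
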